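**Plan**

- Numbering: ring C5 (isopropenyl), C6 (lactone O), C7, C8 (acyloxy), C9, C10 (methyl, vinyl); lactone carbons C11 (methyl, acetoxy) and C12 (C=O).
- Retrosynthetic cuts, in order: the C8–O acyl and C11–O acetyl bonds; C11–CH3 and C11–O; ring bond C7–C8; butenolide O–C12 and C6–C7; C5–C10.
- Enabling feature: C8 is a carbinol carbon bonded to C7, and C7 is β to the lactone carbonyl C12. A C8 ketyl can therefore close ring C5–C10 onto C7 of a C7=C11 butenolide that already carries C6–O.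
- Forward order: chain C8–C9–C10–C5–C6 by [3,3] rearrangement, C6–C7 by acetylide acylation, the butenolide ring, the cyclohexane ring (C7–C8), then C11 oxidation and methylation and the two esters.
- Stereochemistry: C5/C10 from a chair Ireland–Claisen transition state under a chiral boron controller; C6 from catalyst-controlled, Felkin-matched transfer hydrogenation; C7 from the tether and C8 from a chair ketyl transition state; C11 from convex-face methylation of the cis-fused lactone enolate.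

Key step: step 9

Remark (assumption): the (4R,5R)-diazaborolidine in step 3 is assumed to select the enolate face that leads to (2R,3S)-7; if a first run shows the opposite sense, the (4S,5S) reagent is used with no other change.

**Route**

Step 1
Reactants: 1 tert-butyl(but-3-yn-1-yloxy)dimethylsilane
Product: 3 (E)-5-[(tert-butyldimethylsilyl)oxy]-3-methylpent-2-en-1-ol, via alkenylalane 2 (not isolated)
Conditions: AlMe3 (2 equiv), Cp2ZrCl2 (cat.), CH2Cl2, 0 °C→rt; then (CH2O)n, THF, 0 °C→rt; aq. KNaC4H4O6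
Reagents that add atoms: trimethylaluminium, C[Al](C)C; formaldehyde (as paraformaldehyde), C=O
Why: Zirconium-catalysed syn-carboalumination of the terminal alkyne (Negishi carboalumination) places methyl and aluminium cis, and hydroxymethylation of the alkenylalane with retention should fix the E geometry that the later chair rearrangement needs.

Step 2
Reactants: 3 (E)-5-[(tert-butyldimethylsilyl)oxy]-3-methylpent-2-en-1-ol; 4 3-methylbut-3-enoic acid
Product: 5 (E)-5-[(tert-butyldimethylsilyl)oxy]-3-methylpent-2-en-1-yl 3-methylbut-3-enoate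
Conditions: DCC, DMAP (5 mol %), CH2Cl2, 0 °C
Reagents that add atoms: none
Why: Steglich esterification at 0 °C with little DMAP should acylate the primary allylic alcohol without moving the β,γ-double bond of the acid into conjugation.

Step 3
Reactants: 5 (E)-5-[(tert-butyldimethylsilyl)oxy]-3-methylpent-2-en-1-yl 3-methylbut-3-enoate
Product: 7 (2R,3S)-5-[(tert-butyldimethylsilyl)oxy]-3-ethenyl-3-methyl-2-(prop-1-en-2-yl)pentanoic acid, via boron ketene acetal 6 (not isolated)
Conditions: (4R,5R)-2-bromo-4,5-diphenyl-1,3-bis{[3,5-bis(trifluoromethyl)phenyl]sulfonyl}-1,3,2-diazaborolidine (1.2 equiv), i-Pr2NEt, CH2Cl2, −78 °C; then −20 °C→rt; aqueous work-up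
Reagents that add atoms: none
Why: In this enantioselective Ireland–Claisen rearrangement, soft enolisation in CH2Cl2 should give the boron ketene acetal with isopropenyl cis to O–B, a chair transition state with isopropenyl and the C9 chain equatorial then sets C5 and C10 in the (2R,3S) relationship, and the C2-symmetric diazaborolidine selects the enolate face.

Step 4
Reactants: 7 (2R,3S)-5-[(tert-butyldimethylsilyl)oxy]-3-ethenyl-3-methyl-2-(prop-1-en-2-yl)pentanoic acid
Product: 9 (2R,3S)-5-[(tert-butyldimethylsilyl)oxy]-3-ethenyl-N-methoxy-N,3-dimethyl-2-(prop-1-en-2-yl)pentanamide, via acid chloride 8 (not isolated)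
Conditions: 1-chloro-N,N,2-trimethylprop-1-en-1-amine, CH2Cl2, 0 °C→rt; then MeNH(OMe)·HCl, pyridine, 0 °C
Reagents that add atoms: N,O-dimethylhydroxylamine hydrochloride, CNOC.Cl
Why: Weinreb amide formation through an acid chloride made under neutral conditions (Ghosez reagent) suits a hindered acid, and the quaternary neighbour should shield the C5 hydrogen against ketene formation and epimerisation.

Step 5
Reactants: 9 (2R,3S)-5-[(tert-butyldimethylsilyl)oxy]-3-ethenyl-N-methoxy-N,3-dimethyl-2-(prop-1-en-2-yl)pentanamide; 10 3,3,3-triethoxyprop-1-yne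
Product: 12 (5R,6S)-8-[(tert-butyldimethylsilyl)oxy]-6-ethenyl-1,1,1-triethoxy-6-methyl-5-(prop-1-en-2-yl)oct-2-yn-4-one, via lithium acetylide 11 (not isolated)
Conditions: 10, n-BuLi, THF, −78 °C; then 9, −78→0 °C; cold aq. NH4Cl
Reagents that add atoms: none
Why: Acylation of a lithium acetylide by a Weinreb amide should stop at the ketone because the chelated tetrahedral adduct survives until the cold quench, and the orthoester serves as a propiolate anion equivalent that leaves no conjugated ester on the ynone.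

Step 6
Reactants: 12 (5R,6S)-8-[(tert-butyldimethylsilyl)oxy]-6-ethenyl-1,1,1-triethoxy-6-methyl-5-(prop-1-en-2-yl)oct-2-yn-4-one
Product: 14 ethyl (4R,5R,6S)-8-[(tert-butyldimethylsilyl)oxy]-6-ethenyl-4-hydroxy-6-methyl-5-(prop-1-en-2-yl)oct-2-ynoate, via orthoester alcohol 13 (not isolated)
Conditions: Ru(p-cymene)[(R,R)-TsNCHPhCHPhNH] (2 mol %, base-free), i-PrOH, rt; then 0.1 M aq. HCl, THF, 0 °C
Reagents that add atoms: water, O
Why: Noyori asymmetric transfer hydrogenation of the alkynyl ketone should deliver hydride under catalyst control to give the (4R) carbinol (C6), which is also the Felkin–Anh product with the quaternary C10 group anti to the hydride, and the dilute acid then turns the orthoester into the ethyl ester.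

Step 7
Reactants: 14 ethyl (4R,5R,6S)-8-[(tert-butyldimethylsilyl)oxy]-6-ethenyl-4-hydroxy-6-methyl-5-(prop-1-en-2-yl)oct-2-ynoate
Product: 17 (5S)-5-[(1R,2S)-2-ethenyl-4-hydroxy-2-methyl-1-(prop-1-en-2-yl)butyl]furan-2(5H)-one, via Z-hydroxy enoate 15 (not isolated), via silyl butenolide 16 (not isolated)
Conditions: H2 (1 atm), Pd/CaCO3 poisoned with Pb(OAc)2, quinoline, EtOAc, rt; filter; then CSA, MeOH, rt
Reagents that add atoms: none
Why: Lindlar semihydrogenation should stop at the Z-enoate, whose C6 hydroxyl closes the butenolide by lactonisation with retention at C6, and the same methanolic acid removes the primary silyl ether.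

Step 8
Reactants: 17 (5S)-5-[(1R,2S)-2-ethenyl-4-hydroxy-2-methyl-1-(prop-1-en-2-yl)butyl]furan-2(5H)-one
Product: 18 (3S,4R)-3-ethenyl-3,5-dimethyl-4-[(2S)-5-oxo-2,5-dihydrofuran-2-yl]hex-5-enal
Conditions: Dess–Martin periodinane, CH2Cl2, 0 °C→rt
Reagents that add atoms: none
Why: Dess–Martin oxidation converts the primary alcohol into the aldehyde under near-neutral conditions that should leave the butenolide and its C6 stereocentre untouched.

Step 9
Reactants: 18 (3S,4R)-3-ethenyl-3,5-dimethyl-4-[(2S)-5-oxo-2,5-dihydrofuran-2-yl]hex-5-enal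
Product: 20 (3aS,4R,6S,7R,7aR)-6-ethenyl-4-hydroxy-6-methyl-7-(prop-1-en-2-yl)hexahydro-1-benzofuran-2(3H)-one, via samarium enolate 19 (not isolated)
Conditions: SmI2 (2.5 equiv), t-BuOH (2 equiv), THF, −78→−20 °C; aq. NH4Cl
Reagents that add atoms: none
Why: SmI2 reduces the aldehyde to a C8 ketyl radical that adds to C7, the β-carbon of the butenolide, and a second electron transfer gives a samarium enolate at C11/C12 that t-BuOH protonates; this is a reductive ketyl–olefin cyclisation, the closest known cases being SmI2-mediated additions of aldehyde ketyls to α,β-unsaturated esters and lactones. The cyclohexane C5–C10 closes by 6-exo-trig attack. C7 is fixed by the tether, because C8 hangs from C6 through C5, C10 and C9 and can reach C7 only on the face that carries C5, so the lactone ends cis-fused. C8 is fixed by a chair transition state with isopropenyl equatorial, in which the samarium-bound ketyl oxygen takes the equatorial site to avoid the axial C6–O and C10 vinyl groups and the lactone dipole, which places the hydroxyl trans to C11. The step needs chemoselectivity for the aldehyde over the butenolide and for the enoate over the two unactivated alkenes; leaving out HMPA should keep electron transfer at the aldehyde, and the polarity match of the nucleophilic ketyl with the electron-poor C7 should direct the addition.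

Step 10
Reactants: 20 (3aS,4R,6S,7R,7aR)-6-ethenyl-4-hydroxy-6-methyl-7-(prop-1-en-2-yl)hexahydro-1-benzofuran-2(3H)-one
Product: 21 (3aR,4R,6S,7R,7aR)-4-[(tert-butyldimethylsilyl)oxy]-6-ethenyl-6-methyl-7-(prop-1-en-2-yl)hexahydro-1-benzofuran-2(3H)-one
Conditions: TBSOTf, 2,6-lutidine, CH2Cl2, −78→0 °C
Reagents that add atoms: tert-butyldimethylsilyl triflate, CC(C)(C)[Si](C)(C)OS(=O)(=O)C(F)(F)F
Why: Silylation of the equatorial secondary alcohol with a silyl triflate and a hindered pyridine base avoids alkoxide formation and thus translactonisation to C8.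

Step 11
Reactants: 21 (3aR,4R,6S,7R,7aR)-4-[(tert-butyldimethylsilyl)oxy]-6-ethenyl-6-methyl-7-(prop-1-en-2-yl)hexahydro-1-benzofuran-2(3H)-one
Product: 23 (3R,3aR,4R,6S,7R,7aR)-4-[(tert-butyldimethylsilyl)oxy]-6-ethenyl-3-hydroxy-6-methyl-7-(prop-1-en-2-yl)hexahydro-1-benzofuran-2(3H)-one, via potassium enolate 22 (not isolated)
Conditions: KN(SiMe3)2, THF, −78 °C; then 2-(phenylsulfonyl)-3-phenyloxaziridine, −78 °C; aq. NH4Cl
Reagents that add atoms: 2-(phenylsulfonyl)-3-phenyloxaziridine, O=S(=O)(c1ccccc1)N1OC1c1ccccc1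
Why: Enolate hydroxylation with an N-sulfonyloxaziridine (Davis oxidation) installs the C11 oxygen without touching the alkenes, and its configuration, expected from convex-face attack, is erased again in step 13.

Step 12
Reactants: 23 (3R,3aR,4R,6S,7R,7aR)-4-[(tert-butyldimethylsilyl)oxy]-6-ethenyl-3-hydroxy-6-methyl-7-(prop-1-en-2-yl)hexahydro-1-benzofuran-2(3H)-one
Product: 24 (3R,3aS,4R,6S,7R,7aR)-4-[(tert-butyldimethylsilyl)oxy]-6-ethenyl-3-[(2-methoxypropan-2-yl)oxy]-6-methyl-7-(prop-1-en-2-yl)hexahydro-1-benzofuran-2(3H)-one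
Conditions: 2-methoxypropene, PPTS (cat.), CH2Cl2, 0 °C
Reagents that add atoms: 2-methoxypropene, COC(C)=C
Why: Acid-catalysed addition of the alcohol to the enol ether (mixed acetal protection) gives a base-stable group that cannot migrate to the enolate oxygen and brings in no new stereocentre.

Step 13
Reactants: 24 (3R,3aS,4R,6S,7R,7aR)-4-[(tert-butyldimethylsilyl)oxy]-6-ethenyl-3-[(2-methoxypropan-2-yl)oxy]-6-methyl-7-(prop-1-en-2-yl)hexahydro-1-benzofuran-2(3H)-one
Product: 27 (3S,3aR,4R,6S,7R,7aR)-4-[(tert-butyldimethylsilyl)oxy]-6-ethenyl-3-hydroxy-3,6-dimethyl-7-(prop-1-en-2-yl)hexahydro-1-benzofuran-2(3H)-one, via lithium enolate 25 (not isolated), via methylated acetal 26 (not isolated)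
Conditions: LiN(i-Pr)2, THF, −78 °C; MeI, −78→−30 °C; then 1 M aq. HCl, THF, 0 °C
Reagents that add atoms: iodomethane, CI
Why: Enolate alkylation of the α-alkoxy lactone with MeI should occur on the convex face of the cis-fused bicycle, anti to C8, so that methyl ends cis to H7 and the oxygen on the concave face (C11 S), and the dilute acid then cleaves only the acetal.

Step 14
Reactants: 27 (3S,3aR,4R,6S,7R,7aR)-4-[(tert-butyldimethylsilyl)oxy]-6-ethenyl-3-hydroxy-3,6-dimethyl-7-(prop-1-en-2-yl)hexahydro-1-benzofuran-2(3H)-one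
Product: 28 (3S,3aR,4R,6S,7R,7aR)-4-[(tert-butyldimethylsilyl)oxy]-6-ethenyl-3,6-dimethyl-2-oxo-7-(prop-1-en-2-yl)octahydro-1-benzofuran-3-yl acetate
Conditions: Ac2O, DMAP, Et3N, CH2Cl2, rt
Reagents that add atoms: acetic anhydride, CC(=O)OC(C)=O
Why: DMAP-catalysed acetylation converts the tertiary α-hydroxy lactone into the acetate while C8 is still silylated, so no base-sensitive β,γ-unsaturated ester is yet present.

Step 15
Reactants: 28 (3S,3aR,4R,6S,7R,7aR)-4-[(tert-butyldimethylsilyl)oxy]-6-ethenyl-3,6-dimethyl-2-oxo-7-(prop-1-en-2-yl)octahydro-1-benzofuran-3-yl acetate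
Product: 29 (3S,3aS,4R,6S,7R,7aR)-6-ethenyl-4-hydroxy-3,6-dimethyl-2-oxo-7-(prop-1-en-2-yl)octahydro-1-benzofuran-3-yl acetate
Conditions: HF·pyridine, pyridine, THF, 0 °C→rt
Reagents that add atoms: none
Why: Fluoride-mediated desilylation under buffered acidic conditions frees the C8 hydroxyl without forming an alkoxide that could trigger acetyl migration or translactonisation.

Step 16
Reactants: 29 (3S,3aS,4R,6S,7R,7aR)-6-ethenyl-4-hydroxy-3,6-dimethyl-2-oxo-7-(prop-1-en-2-yl)octahydro-1-benzofuran-3-yl acetate; 4 3-methylbut-3-enoic acid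
Product: 30 (3S,3aS,4R,6S,7R,7aR)-3-(acetyloxy)-6-ethenyl-3,6-dimethyl-2-oxo-7-(prop-1-en-2-yl)octahydro-1-benzofuran-4-yl 3-methylbut-3-enoate
Conditions: DCC, DMAP (cat.), CH2Cl2, 0 °C
Reagents that add atoms: none
Why: Steglich esterification of the equatorial secondary alcohol completes the target, and the low temperature and catalytic DMAP should limit isomerisation of the acyl group to the conjugated 3-methylbut-2-enoate.

**Compound list**

1 | tert-butyl(but-3-yn-1-yloxy)dimethylsilane | C#CCCO[Si](C)(C)C(C)(C)C | starting material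
2 | [(E)-4-[(tert-butyldimethylsilyl)oxy]-2-methylbut-1-en-1-yl]dimethylalane | C[Al](C)/C=C(\C)CCO[Si](C)(C)C(C)(C)C | intermediate
3 | (E)-5-[(tert-butyldimethylsilyl)oxy]-3-methylpent-2-en-1-ol | OC/C=C(\C)CCO[Si](C)(C)C(C)(C)C | intermediate
4 | 3-methylbut-3-enoic acid | C=C(C)CC(=O)O | starting material
5 | (E)-5-[(tert-butyldimethylsilyl)oxy]-3-methylpent-2-en-1-yl 3-methylbut-3-enoate | C=C(C)CC(=O)OC/C=C(\C)CCO[Si](C)(C)C(C)(C)C | intermediate
6 | boron ketene acetal of 5 carrying the (4R,5R)-4,5-diphenyl-1,3-bis{[3,5-bis(trifluoromethyl)phenyl]sulfonyl}-1,3,2-diazaborolidin-2-yl group on oxygen, isopropenyl cis to O–B | C=C(C)/C=C(\OB1N(S(=O)(=O)c2cc(cc(c2)C(F)(F)F)C(F)(F)F)[C@H](c2ccccc2)[C@@H](c2ccccc2)N1S(=O)(=O)c1cc(cc(c1)C(F)(F)F)C(F)(F)F)OC/C=C(\C)CCO[Si](C)(C)C(C)(C)C | intermediate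
7 | (2R,3S)-5-[(tert-butyldimethylsilyl)oxy]-3-ethenyl-3-methyl-2-(prop-1-en-2-yl)pentanoic acid | CC(C)(C)[Si](C)(C)OCC[C@@](C)(C=C)[C@@H](C(C)=C)C(=O)O | intermediate
8 | (2R,3S)-5-[(tert-butyldimethylsilyl)oxy]-3-ethenyl-3-methyl-2-(prop-1-en-2-yl)pentanoyl chloride | CC(C)(C)[Si](C)(C)OCC[C@@](C)(C=C)[C@@H](C(C)=C)C(=O)Cl | intermediate
9 | (2R,3S)-5-[(tert-butyldimethylsilyl)oxy]-3-ethenyl-N-methoxy-N,3-dimethyl-2-(prop-1-en-2-yl)pentanamide | CC(C)(C)[Si](C)(C)OCC[C@@](C)(C=C)[C@@H](C(C)=C)C(=O)N(C)OC | intermediate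
10 | 3,3,3-triethoxyprop-1-yne | C#CC(OCC)(OCC)OCC | starting material
11 | lithium 3,3,3-triethoxyprop-1-yn-1-ide | [Li]C#CC(OCC)(OCC)OCC | intermediate
12 | (5R,6S)-8-[(tert-butyldimethylsilyl)oxy]-6-ethenyl-1,1,1-triethoxy-6-methyl-5-(prop-1-en-2-yl)oct-2-yn-4-one | CC(C)(C)[Si](C)(C)OCC[C@@](C)(C=C)[C@@H](C(C)=C)C(=O)C#CC(OCC)(OCC)OCC | intermediate
13 | (4R,5R,6S)-8-[(tert-butyldimethylsilyl)oxy]-6-ethenyl-1,1,1-triethoxy-6-methyl-5-(prop-1-en-2-yl)oct-2-yn-4-ol | CC(C)(C)[Si](C)(C)OCC[C@@](C)(C=C)[C@@H](C(C)=C)[C@@H](O)C#CC(OCC)(OCC)OCC | intermediate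
14 | ethyl (4R,5R,6S)-8-[(tert-butyldimethylsilyl)oxy]-6-ethenyl-4-hydroxy-6-methyl-5-(prop-1-en-2-yl)oct-2-ynoate | CC(C)(C)[Si](C)(C)OCC[C@@](C)(C=C)[C@@H](C(C)=C)[C@@H](O)C#CC(=O)OCC | intermediate
15 | ethyl (2Z,4S,5R,6S)-8-[(tert-butyldimethylsilyl)oxy]-6-ethenyl-4-hydroxy-6-methyl-5-(prop-1-en-2-yl)oct-2-enoate | CC(C)(C)[Si](C)(C)OCC[C@@](C)(C=C)[C@@H](C(C)=C)[C@@H](O)/C=C\C(=O)OCC | intermediate
16 | (5S)-5-[(1R,2S)-4-[(tert-butyldimethylsilyl)oxy]-2-ethenyl-2-methyl-1-(prop-1-en-2-yl)butyl]furan-2(5H)-one | CC(C)(C)[Si](C)(C)OCC[C@@](C)(C=C)[C@@H](C(C)=C)[C@H]1OC(=O)C=C1 | intermediate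
17 | (5S)-5-[(1R,2S)-2-ethenyl-4-hydroxy-2-methyl-1-(prop-1-en-2-yl)butyl]furan-2(5H)-one | OCC[C@@](C)(C=C)[C@@H](C(C)=C)[C@H]1OC(=O)C=C1 | intermediate
18 | (3S,4R)-3-ethenyl-3,5-dimethyl-4-[(2S)-5-oxo-2,5-dihydrofuran-2-yl]hex-5-enal | O=CC[C@@](C)(C=C)[C@@H](C(C)=C)[C@H]1OC(=O)C=C1 | intermediate
19 | bis(diiodosamarium) C8-alkoxide C12-enolate of 20 (trivalent samarium) | C=C[C@]1(C)C[C@@H](O[Sm](I)I)[C@H]2[C@H](OC(O[Sm](I)I)=C2)[C@@H]1C(=C)C | intermediate
20 | (3aS,4R,6S,7R,7aR)-6-ethenyl-4-hydroxy-6-methyl-7-(prop-1-en-2-yl)hexahydro-1-benzofuran-2(3H)-one | C=C[C@]1(C)C[C@@H](O)[C@H]2[C@H](OC(=O)C2)[C@@H]1C(=C)C | intermediate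
21 | (3aR,4R,6S,7R,7aR)-4-[(tert-butyldimethylsilyl)oxy]-6-ethenyl-6-methyl-7-(prop-1-en-2-yl)hexahydro-1-benzofuran-2(3H)-one | C=C[C@]1(C)C[C@@H](O[Si](C)(C)C(C)(C)C)[C@H]2[C@H](OC(=O)C2)[C@@H]1C(=C)C | intermediate
22 | potassium C12-enolate of 21 | C=C[C@]1(C)C[C@@H](O[Si](C)(C)C(C)(C)C)[C@H]2[C@H](OC([O-])=C2)[C@@H]1C(=C)C.[K+] | intermediate
23 | (3R,3aR,4R,6S,7R,7aR)-4-[(tert-butyldimethylsilyl)oxy]-6-ethenyl-3-hydroxy-6-methyl-7-(prop-1-en-2-yl)hexahydro-1-benzofuran-2(3H)-one | C=C[C@]1(C)C[C@@H](O[Si](C)(C)C(C)(C)C)[C@H]2[C@H](OC(=O)[C@@H]2O)[C@@H]1C(=C)C | intermediate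
24 | (3R,3aS,4R,6S,7R,7aR)-4-[(tert-butyldimethylsilyl)oxy]-6-ethenyl-3-[(2-methoxypropan-2-yl)oxy]-6-methyl-7-(prop-1-en-2-yl)hexahydro-1-benzofuran-2(3H)-one | C=C[C@]1(C)C[C@@H](O[Si](C)(C)C(C)(C)C)[C@H]2[C@H](OC(=O)[C@@H]2OC(C)(C)OC)[C@@H]1C(=C)C | intermediate
25 | lithium C12-enolate of 24 | C=C[C@]1(C)C[C@@H](O[Si](C)(C)C(C)(C)C)[C@H]2[C@H](OC([O-])=C2OC(C)(C)OC)[C@@H]1C(=C)C.[Li+] | intermediate
26 | (3S,3aR,4R,6S,7R,7aR)-4-[(tert-butyldimethylsilyl)oxy]-6-ethenyl-3-[(2-methoxypropan-2-yl)oxy]-3,6-dimethyl-7-(prop-1-en-2-yl)hexahydro-1-benzofuran-2(3H)-one | C=C[C@]1(C)C[C@@H](O[Si](C)(C)C(C)(C)C)[C@H]2[C@H](OC(=O)[C@@]2(C)OC(C)(C)OC)[C@@H]1C(=C)C | intermediate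
27 | (3S,3aR,4R,6S,7R,7aR)-4-[(tert-butyldimethylsilyl)oxy]-6-ethenyl-3-hydroxy-3,6-dimethyl-7-(prop-1-en-2-yl)hexahydro-1-benzofuran-2(3H)-one | C=C[C@]1(C)C[C@@H](O[Si](C)(C)C(C)(C)C)[C@H]2[C@H](OC(=O)[C@@]2(C)O)[C@@H]1C(=C)C | intermediate
28 | (3S,3aR,4R,6S,7R,7aR)-4-[(tert-butyldimethylsilyl)oxy]-6-ethenyl-3,6-dimethyl-2-oxo-7-(prop-1-en-2-yl)octahydro-1-benzofuran-3-yl acetate | C=C[C@]1(C)C[C@@H](O[Si](C)(C)C(C)(C)C)[C@H]2[C@H](OC(=O)[C@@]2(C)OC(C)=O)[C@@H]1C(=C)C | intermediate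
29 | (3S,3aS,4R,6S,7R,7aR)-6-ethenyl-4-hydroxy-3,6-dimethyl-2-oxo-7-(prop-1-en-2-yl)octahydro-1-benzofuran-3-yl acetate | C=C[C@]1(C)C[C@@H](O)[C@H]2[C@H](OC(=O)[C@@]2(C)OC(C)=O)[C@@H]1C(=C)C | intermediate
30 | (3S,3aS,4R,6S,7R,7aR)-3-(acetyloxy)-6-ethenyl-3,6-dimethyl-2-oxo-7-(prop-1-en-2-yl)octahydro-1-benzofuran-4-yl 3-methylbut-3-enoate | C=C[C@]1(C)C[C@@H](OC(=O)CC(=C)C)[C@H]2[C@H](OC(=O)[C@@]2(C)OC(C)=O)[C@@H]1C(=C)C | target

**Step count and risks**

Total step count: 16. Longest linear sequence: 16 steps (1 to 30); compounds 4 and 10 enter as purchased reagents.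

Steps most likely to fail:

1. Step 3. The boron enolate geometry or the facial control may be incomplete during the slow rearrangement, which would leak the C5/C10 diastereomer or the enantiomer. Fallback: setting out from ester 5, an achiral Ireland–Claisen rearrangement (KN(SiMe3)2, Me3SiCl, toluene, −78 °C→rt), which should give the same enolate geometry, passes through the trimethylsilyl ketene acetal F1 and the racemic trimethylsilyl ester F2 to the racemic acid F3 after aqueous work-up. The acid is resolved by crystallising its 1-phenylethylammonium salt F4 (amine enantiomer chosen for (2R,3S)-7), the salt of the acid's antipode F5 staying in the mother liquor, and aqueous HCl then returns the route to acid 7.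

2. Step 9. Electron transfer to the butenolide (ring opening), pinacol dimerisation of the aldehyde, or erosion of the C8 selectivity may compete with the cyclisation. Fallback: setting out from aldehyde 18, the C7–C8 bond is made by polar umpolung instead. An intramolecular Stetter reaction (achiral triazolium carbene precursor, i-Pr2NEt, toluene) adds the C8 acyl anion equivalent to C7 on the same tether-controlled face and gives the 8-oxo cis-fused lactone F6. LiBH(s-Bu)3 at −78 °C should attack from the equatorial side, away from the axial C6–O and vinyl groups, to give the axial 8-epi alcohol F7. Mitsunobu inversion with chloroacetic acid (PPh3, DIAD) gives the equatorial chloroacetate F8, and thiourea with NaHCO3 removes the chloroacetyl group to rejoin the route at alcohol 20.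

3. Step 13. Deprotonation of the concave C11–H beside the bulky acetal may be slow, and O-alkylation or imperfect facial selectivity may follow. Fallback: setting out from hydroxy lactone 23, the acetal is omitted; 2.2 equivalents of LiN(i-Pr)2 in THF/DMPU generate the dilithium alkoxide–enolate F9, whose C-methylation with MeI on the convex face (dianion alkylation of an α-hydroxy ester) gives alcohol 27 directly.

**Further compounds**

F1 | step 3 | trimethylsilyl ketene acetal of 5, isopropenyl cis to O–Si | C=C(C)/C=C(\O[Si](C)(C)C)OC/C=C(\C)CCO[Si](C)(C)C(C)(C)C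
F2 | step 3 | racemic trimethylsilyl (2R*,3S*)-5-[(tert-butyldimethylsilyl)oxy]-3-ethenyl-3-methyl-2-(prop-1-en-2-yl)pentanoate | CC(C)(C)[Si](C)(C)OCC[C@@](C)(C=C)[C@@H](C(C)=C)C(=O)O[Si](C)(C)C.CC(C)(C)[Si](C)(C)OCC[C@](C)(C=C)[C@H](C(C)=C)C(=O)O[Si](C)(C)C
F3 | step 3 | racemic (2R*,3S*)-5-[(tert-butyldimethylsilyl)oxy]-3-ethenyl-3-methyl-2-(prop-1-en-2-yl)pentanoic acid | CC(C)(C)[Si](C)(C)OCC[C@@](C)(C=C)[C@@H](C(C)=C)C(=O)O.CC(C)(C)[Si](C)(C)OCC[C@](C)(C=C)[C@H](C(C)=C)C(=O)O
F4 | step 3 | 1-phenylethylammonium salt of acid 7 (amine stereochemistry not shown here or in F5) | CC(C)(C)[Si](C)(C)OCC[C@@](C)(C=C)[C@@H](C(C)=C)C(=O)[O-].CC([NH3+])c1ccccc1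
F5 | step 3 | 1-phenylethylammonium salt of the (2S,3R) acid | CC(C)(C)[Si](C)(C)OCC[C@](C)(C=C)[C@H](C(C)=C)C(=O)[O-].CC([NH3+])c1ccccc1
F6 | step 9 | (3aR,6S,7R,7aR)-6-ethenyl-6-methyl-7-(prop-1-en-2-yl)hexahydro-1-benzofuran-2,4-dione | C=C[C@]1(C)CC(=O)[C@H]2[C@H](OC(=O)C2)[C@@H]1C(=C)C
F7 | step 9 | (3aS,4S,6S,7R,7aR)-6-ethenyl-4-hydroxy-6-methyl-7-(prop-1-en-2-yl)hexahydro-1-benzofuran-2(3H)-one | C=C[C@]1(C)C[C@H](O)[C@H]2[C@H](OC(=O)C2)[C@@H]1C(=C)C
F8 | step 9 | (3aS,4R,6S,7R,7aR)-6-ethenyl-6-methyl-2-oxo-7-(prop-1-en-2-yl)octahydro-1-benzofuran-4-yl chloroacetate | C=C[C@]1(C)C[C@@H](OC(=O)CCl)[C@H]2[C@H](OC(=O)C2)[C@@H]1C(=C)C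
F9 | step 13 | dilithium C11-alkoxide C12-enolate of 23 | C=C[C@]1(C)C[C@@H](O[Si](C)(C)C(C)(C)C)[C@H]2[C@H](OC([O-])=C2[O-])[C@@H]1C(=C)C.[Li+].[Li+]
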